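- Pitfall: Sunday's X of 0% at 2.50 min looks like a clean reaction, but J still stood at 95.6% and E at 5.0%, so these readings say little about E competing with J for G.

| flask | J | G | remark | time |
|---|---|---|---|---|
| Sunday's | 10 mM | 0.60 equiv | run made earlier |  |
| noon | 10 mM | 1.20 equiv |  | 25 min |
| summer | 10 mM | 1.20 equiv |  | 50 min |

Sunday's run (percent of the J charged)

| time / min | E / % | J / % | X / % |
|---|---|---|---|
| 0.200 | 1.0 | 99.6 | 0 |
| 0.667 | 0.7 | 98.0 | 0.5 |
| 1.33 | 3.1 | 97.1 | 0.8 |
| 2.00 | 3.5 | 95.3 | 0 |
| 2.50 | 5.0 | 95.6 | 0 |

(standard deviation of a reading: 0.5 percentage points)

- a reading or a percentage of X counts all its forms, free or not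
- a reading of J is of its free form alone

- which of these there is most of at the end, counted by the J in it, noon (E / X / J)
- which of these there is most of at the end, counted by the J in it, summer (E / X / J)
- how much there is at the end of the one of these that leads, in percent of the J charged: noon
- how much there is at the end of the one of these that leads, in percent of the J charged: summer

- Divide the two rates and time drops out: each J lost makes one E, and meanwhile s·cE/cJ of an E goes on to X. With x as free J in parts of the J charged, E in the same parts is (x^s − x)/(1 − s).
- I take s = 0.500 from the forecast's “probably near half”; s is the selectivity factor, the rate constant of E with G over that of J with G. Sunday's run gives it no firm value, so this is an assumption.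
- On this curve, E tops out at 50.0%, with J at 25.0%.
- Ledger for noon, my own reckoning on the forecast's J of 49%: you charge 12.0 mM of G, less than the 20.0 mM that full conversion to X takes, so G is the limiting reagent.
- Entry one: the curve puts E at 42.0%, below J, and that E holds 4.20 mM of G.
- Entry two: I book the remaining 9.00% of the J charged as X, at two G each, which holds 1.80 mM.
- Closing the books: my estimate for noon leaves 6.00 mM of G unspent.
- The forecast: noon leads with J at 49% (43% to 57%); summer leads with E at 49% (37% to 66%).
- The flasks: noon leads with J at 49.9%; summer leads with E at 46.8%.

    J + G → E (k = 3.60 /M/min)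
    G + E → X (k = 1.20 /M/min)
    J + X ⇌ L, settled at all times (K = 4700 /M)
    G ⇌ Z (K = 11.0, k = 0.0190 /min)

- Summer at 50.0 min has not come to rest: at its free J of 37.4%, the curve gives E 47.5%, and the flask holds 46.8%. The neighbour charged with 17 mM of J ends with J at 23.5%, where the curve gives 50.0% and the flask holds 51.0%. Left ten times as long, to 500 min, summer's J falls to 18.3%, its E reaches 51.7%, its X, bound forms counted, reaches 15.8%, and its free G stands at 1.60% of its charge.

The readings are simulated for substances that don't exist, noise included.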